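(The numbers are invented; the result is computed.)

The ratio of the constant with which Q takes J away to the constant with which Q makes J from Z, σ = 0.327 at 100 °C, the selectivity factor, is the quantity we carry through these flasks.

    Q + J → Q.J (k1 = 4.9 /M/h, Ea1 = 87.0 kJ/mol)
    Z + Q → J + E (k2 = 15 /M/h, Ea2 = 74.0 kJ/mol)
    L ⇌ E, rate k3*(cs3 - [E]) while solid is left; crystals form when [E] > cs3 (cs3 = 4.1 mM, k3 = 1.0 /h)
    (constants at 100 °C)

| flask | Z | Q | time | remark | temperature |
|---|---|---|---|---|---|
| south | 0.020 M (fed, over 6.0 d) | 1.02 equiv | 10 d | the addition at 70 °C, then warmed to 100 °C; the feed brings no volume worth counting |  |
| south-east | 0.020 M | 1.02 equiv | 10 d | everything together at the start | 100 °C |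
| north-east | 0.020 M | 1.02 equiv | 10 d | everything together at the start at 70 °C, warmed to 100 °C at 6.0 d |  |
| south-west | 0.020 M | 1.02 equiv (fed, over 6.0 d) | 10 d | all else is in the flask from the start; the feed brings no volume worth counting | 100 °C |
| north-west | 0.020 M | 1.02 equiv (fed, over 40 h) | 10 d | all else is in the flask from the start; the feed brings no volume worth counting | 100 °C |

- E is meant together with its L
- solid, in amounts per volume of the solution: L
- at 100 °C the constants are as listed, elsewhere as the activation energies make them

* the flask with the highest amount of J, in percent of the Z charged ("all alike" if they lie within 1.5 percentage points) (south / south-east / north-east / south-west / north-west / all alike)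
* final J, as a percentage of the Z charged, in south
* final J, as a percentage of the Z charged, in south-east
* final J, as a percentage of the Z charged, in north-east
* final J, as a percentage of the Z charged, in south-west
* final J, as a percentage of the Z charged, in north-west

Does the way Q goes in matter? Both steps are first order in Q, so [Q] cancels from their ratio: each Z spent makes one J and takes back σ[J]/[Z] of one. South-east, south-west and north-west, each with its Z in the flask from the start and each at 100 °C, therefore share one curve, and they share its end point if free Q reaches nil; for a measure of the time this takes we have the half-life of Z as charged in south-east, 0.094 d, which is far shorter than the 10 d allowed.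

How much J lies on that curve? With x and y the Z and J as fractions of the Z charged, the curve is y = (x^σ − x)/(1 − σ). Since Q is spent once on each Z and once on each Q.J, the balance at nil free Q is y = 2 − e − 2x, with e = 1.02 equiv. We guess x = 0.5 and go round, curve then balance: y = 44.2% gives x = 0.269, then y = 56.8% gives x = 0.206, and once more y = 58.0%.

What does cold buy? The step that takes J away has 87.0 kJ/mol against 74.0 kJ/mol, so at 70 °C σ falls to 0.226. The same rounds, started from our last x, give 63.8%, then x = 0.171 and y = 64.6%. Whatever north-east still has to do after warming runs at the larger σ, so we place north-east between 58.0% and 64.6%. South runs its feed at the same cold σ, but its Z enters slowly, so this curve does not hold there and we give south no number.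

The forecast chose north-east, with 53.5%, 58.1%, 63.5%, 58.1% and 58.1% in the order asked, holding that “feeding Q therefore changes nothing once it is all consumed”.

The flasks give north-east as the highest: south 54.2%, south-east 58.1%, north-east 63.4%, south-west 58.1%, north-west 58.1%.

Put back into the curve at σ, south-east's final Z of 20% gives 58.1% of J, and south-west's 20% gives 58.1%. North-east ends with Q at 0% of its charge and Z at 17%, and the same stands at 100 d: ten times the time moves its J by −1.0 × 10⁻⁵ percentage point, to 63.4%. South, with Q at 0% and Z at 22%, stands at 54.2% of J after that long.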